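The flavone is cut at C4–C4a and at C5–O, the two bonds that an aryne at C4a–C5 of ring A can form at once. Ring A shows exactly this pattern: the C4 acyl carbon on C4a and an oxygen on the neighbouring C5, flanked by C6–H and by the C8a oxygen. In a single operation a 3-alkoxyaryne, released from a 2-silylaryl triflate, takes up (Z)-2-methoxy-3-(2-methoxyphenyl)acrylic acid across its acyl C–O bond, so that C2, C3, C4, the 3-methoxy group and ring B arrive together as an ortho-hydroxyaryl enone. The C8a oxygen travels as a methoxymethyl ether and later closes ring C as O1.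

Key step: step 6

Remark on the chemistry: in the phenol that results from oxidising the formyl group of the starting hydroxy aldehyde, both carbons ortho to the new hydroxyl are flanked by a second oxygen, so a directed metalation cannot be relied on to tell them apart; silicon is therefore delivered to a carbon that is brominated at the aldehyde stage. The three starting materials are taken as commercially available, and the enol ether is carried as the Z isomer, although its geometry is lost in the last step.

Step 1
Reactants: 1 3-hydroxy-4,5-dimethoxybenzaldehyde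
Product: 2 2-bromo-3-hydroxy-4,5-dimethoxybenzaldehyde
Conditions: Br2 (1.05 equiv), NaOAc, AcOH, rt
Reagents that add atoms: bromine, BrBr
Why: Electrophilic aromatic bromination should go to C2, the only free position ortho to the hydroxyl and also para to the 5-methoxy group, the same preference by which isovanillin is brominated between its hydroxyl and formyl groups.

Step 2
Reactants: 2 2-bromo-3-hydroxy-4,5-dimethoxybenzaldehyde
Product: 3 2-bromo-4,5-dimethoxy-3-(methoxymethoxy)benzaldehyde
Conditions: MOMCl, K2CO3, acetone, 0 °C → rt
Reagents that add atoms: chloromethyl methyl ether, COCCl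
Why: Williamson-type O-alkylation of the acidic ortho-bromophenol installs an acetal that keeps the future O1 distinct from the other ring oxygens and tolerates peracid, organolithium and fluoride.

Step 3
Reactants: 3 2-bromo-4,5-dimethoxy-3-(methoxymethoxy)benzaldehyde
Product: 5 2-bromo-4,5-dimethoxy-3-(methoxymethoxy)phenol, via aryl formate 4 (not isolated)
Conditions: mCPBA, CH2Cl2, 0 °C → rt; then K2CO3 (cat.), MeOH, rt
Reagents that add atoms: 3-chloroperoxybenzoic acid, OOC(=O)c1cccc(Cl)c1
Why: Baeyer–Villiger oxidation in which the electron-rich, ortho-substituted aryl group migrates in preference to hydride, followed by methanolysis of the labile formate; a peracid is chosen because alkaline peroxide (Dakin conditions) needs a free ortho or para hydroxyl and acidic peroxide would cleave the acetal.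

Step 4
Reactants: 5 2-bromo-4,5-dimethoxy-3-(methoxymethoxy)phenol
Product: 8 4,5-dimethoxy-3-(methoxymethoxy)-2-(trimethylsilyl)phenyl trifluoromethanesulfonate, via silyl ether 6 (not isolated), via lithium silylphenolate 7 (not isolated)
Conditions: HMDS, THF, reflux, then evaporation; n-BuLi, THF, −78 °C; Tf2O, −78 °C → rt
Reagents that add atoms: hexamethyldisilazane, C[Si](C)(C)N[Si](C)(C)C; trifluoromethanesulfonic anhydride, O=S(=O)(OS(=O)(=O)C(F)(F)F)C(F)(F)F
Why: O-silylation, bromine–lithium exchange and 1,3 O→C silyl shift (retro-Brook rearrangement) put silicon exactly on the carbon that carried bromine, and the resulting lithium phenoxide is triflated in the same flask, the standard way to 2-(trimethylsilyl)aryl triflates.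

Step 5
Reactants: 9 2-methoxybenzaldehyde; 10 methyl methoxyacetate
Product: 12 (Z)-2-methoxy-3-(2-methoxyphenyl)prop-2-enoic acid, via methyl ester 11 (not isolated)
Conditions: NaOMe, MeOH, 0 °C → reflux; then aq NaOH, reflux; HCl
Reagents that add atoms: sodium hydroxide, [Na+].[OH-]
Why: Claisen-type aldol condensation of the ester enolate with the non-enolisable aldehyde and E1cB dehydration should give the thermodynamically preferred isomer with aryl trans to the carboxyl group (Z by the sequence rules), and saponification in the same pot converges all material on the crystalline acid; no stereocentre is formed.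

Step 6
Reactants: 8 4,5-dimethoxy-3-(methoxymethoxy)-2-(trimethylsilyl)phenyl trifluoromethanesulfonate (1.3 equiv); 12 (Z)-2-methoxy-3-(2-methoxyphenyl)prop-2-enoic acid
Product: 14 (Z)-1-[6-hydroxy-3,4-dimethoxy-2-(methoxymethoxy)phenyl]-2-methoxy-3-(2-methoxyphenyl)prop-2-en-1-one, via aryne 13 (not isolated)
Conditions: CsF (4 equiv), THF, 125 °C, sealed tube
Reagents that add atoms: none
Why: Fluoride attacks silicon of 8 and the aryl anion expels triflate to give aryne 13; the caesium carboxylate of 12 adds to its C5 terminus (the carbon next to C6–H), the aryl anion formed at C4a attacks the neighbouring ester carbonyl through a transient four-membered alkoxide, and cleavage of the acyl C–O bond leaves the ketone on C4a and the phenoxide on C5. The closest known reaction is the fluoride-mediated insertion of arynes into the C–O bond of carboxylic acids, which gives ortho-hydroxyaryl ketones in hot THF; it is applied here to an α,β-unsaturated acid and a trioxygenated aryne. The product contains no new ring, so the only closure is the transient 4-exo-trig one of the acyl shift, and no stereocentre is created; the Z enol ether is not touched. The step needs regioselective carboxylate addition at C5, which the methoxymethoxy group on C8a should secure, because a 3-alkoxyaryne is distorted toward attack at the remote terminus and the carbanion developing at C4a is stabilised inductively by the adjacent oxygen. It also needs acyl transfer to outrun protonation of the aryl anion, which the aprotic medium, the high temperature and the proximity of the ester carbonyl favour. Conjugate closure of the C5 phenoxide onto the enone would be reversible, and any such isomer reopens under the basic conditions of step 7.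

Step 7
Reactants: 14 (Z)-1-[6-hydroxy-3,4-dimethoxy-2-(methoxymethoxy)phenyl]-2-methoxy-3-(2-methoxyphenyl)prop-2-en-1-one
Product: 15 (Z)-2-methoxy-3-(2-methoxyphenyl)-1-[3,4,6-trimethoxy-2-(methoxymethoxy)phenyl]prop-2-en-1-one
Conditions: MeI, K2CO3, DMF, 40 °C
Reagents that add atoms: iodomethane, CI
Why: Williamson O-methylation of the chelated C5 phenol fixes the C5 methoxy group while the C8a oxygen stays masked, and under the same base any flavanone-type isomer of 14 should reopen by E1cB and be trapped as the same ether.

Step 8
Reactants: 15 (Z)-2-methoxy-3-(2-methoxyphenyl)-1-[3,4,6-trimethoxy-2-(methoxymethoxy)phenyl]prop-2-en-1-one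
Product: 16 (Z)-1-(2-hydroxy-3,4,6-trimethoxyphenyl)-2-methoxy-3-(2-methoxyphenyl)prop-2-en-1-one
Conditions: HCl (conc., cat.), MeOH–THF, 40 °C
Reagents that add atoms: none
Why: Acid-catalysed transacetalisation of the aryl methoxymethyl ether ortho to the ketone should be mild enough to spare the methyl aryl ethers and the carbonyl-conjugated enol ether, which the adjacent ketone deactivates toward protonation; partial acid-induced closure to the flavanone would not matter, since that isomer is also oxidised in step 9.

Step 9
Reactants: 16 (Z)-1-(2-hydroxy-3,4,6-trimethoxyphenyl)-2-methoxy-3-(2-methoxyphenyl)prop-2-en-1-one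
Product: 17 3,5,7,8-tetramethoxy-2-(2-methoxyphenyl)-4H-chromen-4-one
Conditions: I2 (10 mol %), DMSO, 120 °C
Reagents that add atoms: none
Why: Iodine/DMSO oxidative cyclisation of a 2'-hydroxychalcone, by 6-endo oxa-Michael addition of the C8a hydroxyl to C2, iodination at C3 and loss of HI, with DMSO reoxidising iodide so that iodine is catalytic and the C3 methoxy group a spectator.

Compound list
1 | 3-hydroxy-4,5-dimethoxybenzaldehyde | COc1cc(C=O)cc(O)c1OC | starting material
2 | 2-bromo-3-hydroxy-4,5-dimethoxybenzaldehyde | COc1cc(C=O)c(Br)c(O)c1OC | intermediate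
3 | 2-bromo-4,5-dimethoxy-3-(methoxymethoxy)benzaldehyde | COCOc1c(Br)c(C=O)cc(OC)c1OC | intermediate
4 | 2-bromo-4,5-dimethoxy-3-(methoxymethoxy)phenyl formate | COCOc1c(Br)c(OC=O)cc(OC)c1OC | intermediate
5 | 2-bromo-4,5-dimethoxy-3-(methoxymethoxy)phenol | COCOc1c(Br)c(O)cc(OC)c1OC | intermediate
6 | [2-bromo-4,5-dimethoxy-3-(methoxymethoxy)phenoxy](trimethyl)silane | COCOc1c(Br)c(O[Si](C)(C)C)cc(OC)c1OC | intermediate
7 | lithium 4,5-dimethoxy-3-(methoxymethoxy)-2-(trimethylsilyl)phenolate | [Li+].[O-]c1cc(OC)c(OC)c(OCOC)c1[Si](C)(C)C | intermediate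
8 | 4,5-dimethoxy-3-(methoxymethoxy)-2-(trimethylsilyl)phenyl trifluoromethanesulfonate | COCOc1c(OC)c(OC)cc(OS(=O)(=O)C(F)(F)F)c1[Si](C)(C)C | intermediate
9 | 2-methoxybenzaldehyde | COc1ccccc1C=O | starting material
10 | methyl methoxyacetate | COCC(=O)OC | starting material
11 | methyl (Z)-2-methoxy-3-(2-methoxyphenyl)prop-2-enoate | COc1ccccc1/C=C(\OC)C(=O)OC | intermediate
12 | (Z)-2-methoxy-3-(2-methoxyphenyl)prop-2-enoic acid | COc1ccccc1/C=C(\OC)C(=O)O | intermediate
13 | 4,5-dimethoxy-3-(methoxymethoxy)benzyne (1,2-didehydro-4,5-dimethoxy-3-(methoxymethoxy)benzene) | COCOC1=C(OC)C(OC)=CC#C1 | intermediate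
14 | (Z)-1-[6-hydroxy-3,4-dimethoxy-2-(methoxymethoxy)phenyl]-2-methoxy-3-(2-methoxyphenyl)prop-2-en-1-one | COc1ccccc1/C=C(\OC)C(=O)c1c(O)cc(OC)c(OC)c1OCOC | intermediate
15 | (Z)-2-methoxy-3-(2-methoxyphenyl)-1-[3,4,6-trimethoxy-2-(methoxymethoxy)phenyl]prop-2-en-1-one | COc1ccccc1/C=C(\OC)C(=O)c1c(OC)cc(OC)c(OC)c1OCOC | intermediate
16 | (Z)-1-(2-hydroxy-3,4,6-trimethoxyphenyl)-2-methoxy-3-(2-methoxyphenyl)prop-2-en-1-one | COc1ccccc1/C=C(\OC)C(=O)c1c(OC)cc(OC)c(OC)c1O | intermediate
17 | 3,5,7,8-tetramethoxy-2-(2-methoxyphenyl)-4H-chromen-4-one | COc1ccccc1-c1oc2c(OC)c(OC)cc(OC)c2c(=O)c1OC | target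

Total step count: 9. Longest linear sequence: 8 steps (steps 1–4 and 6–9).

Steps most likely to fail

Step 6 (aryne insertion). The aryl anion may be protonated before the acyl group migrates, leaving only the O-aryl ester. The electron-rich aryne may also add the carboxylate with eroded regiochemistry, or be consumed by the product phenoxide. The fallback sets out from 5 and 12 and comes back at 15, replacing steps 6 and 7 by a classical aryllithium acylation. Phenol 5 is O-methylated (MeI, K2CO3, DMF) to 2-bromo-1,4,5-trimethoxy-3-(methoxymethoxy)benzene F1. Acid 12 is converted with carbonyldiimidazole and then MeNH(OMe)·HCl into (Z)-N,2-dimethoxy-3-(2-methoxyphenyl)-N-methylprop-2-enamide F2. Bromine–lithium exchange on F1 (n-BuLi, THF, −78 °C) gives [3,4,6-trimethoxy-2-(methoxymethoxy)phenyl]lithium F3, which should add to the N-methoxy-N-methylamide F2 and release ketone 15 from the chelated tetrahedral adduct on work-up.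

Step 9 (oxidative ring closure). The closure may stall at the flavanone stage, or hot iodine and hydrogen iodide may iodinate the very electron-rich C6 position of ring A or dealkylate the C5 ether. The fallback sets out from 16 and comes back at 17, separating ring closure from dehydrogenation. Compound 16 is cyclised under mild base (NaOAc, EtOH, reflux) by 6-endo oxa-Michael addition to racemic trans-3,5,7,8-tetramethoxy-2-(2-methoxyphenyl)-2,3-dihydro-4H-chromen-4-one F4. This flavanone is then dehydrogenated with DDQ in 1,4-dioxane at reflux to 17; its two stereocentres are of no consequence because both are lost.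

Step 1 (bromination). Substitution may occur para to the hydroxyl (at C6) or twice, which would misplace the silicon. The fallback sets out from 1 and comes back at 8, making the C–Si bond by directed ortho-metalation instead. Compound 1 is protected (MOMCl, K2CO3, acetone) as 3,4-dimethoxy-5-(methoxymethoxy)benzaldehyde F5, oxidised with mCPBA to 3,4-dimethoxy-5-(methoxymethoxy)phenyl formate F6 and methanolysed to 3,4-dimethoxy-5-(methoxymethoxy)phenol F7. Isopropyl isocyanate and Et3N give 3,4-dimethoxy-5-(methoxymethoxy)phenyl N-(propan-2-yl)carbamate F8. N-silylation in the flask (TBSOTf, TMEDA, Et2O) gives 3,4-dimethoxy-5-(methoxymethoxy)phenyl N-[tert-butyl(dimethyl)silyl]-N-(propan-2-yl)carbamate F9. n-BuLi/TMEDA at −78 °C should lithiate between the carbamate and acetal oxygens, the acetal being a stronger co-director than the methoxy group on the other flank. TMSCl then gives 4,5-dimethoxy-3-(methoxymethoxy)-2-(trimethylsilyl)phenyl N-[tert-butyl(dimethyl)silyl]-N-(propan-2-yl)carbamate F10, and acidic work-up gives 4,5-dimethoxy-3-(methoxymethoxy)-2-(trimethylsilyl)phenyl N-(propan-2-yl)carbamate F11. DBU and Et2NH in MeCN at 40 °C release 4,5-dimethoxy-3-(methoxymethoxy)-2-(trimethylsilyl)phenol F12, which PhNTf2 converts into 8 in the same flask.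

Further compounds
F1 | step 6 | 2-bromo-1,4,5-trimethoxy-3-(methoxymethoxy)benzene | COCOc1c(Br)c(OC)cc(OC)c1OC
F2 | step 6 | (Z)-N,2-dimethoxy-3-(2-methoxyphenyl)-N-methylprop-2-enamide | COc1ccccc1/C=C(\OC)C(=O)N(C)OC
F3 | step 6 | [3,4,6-trimethoxy-2-(methoxymethoxy)phenyl]lithium | [Li]c1c(OC)cc(OC)c(OC)c1OCOC
F4 | step 9 | rac-(2R,3R)-3,5,7,8-tetramethoxy-2-(2-methoxyphenyl)-2,3-dihydro-4H-chromen-4-one (trans, one enantiomer drawn) | COc1ccccc1[C@@H]1[C@@H](OC)C(=O)c2c(OC)cc(OC)c(OC)c2O1
F5 | step 1 | 3,4-dimethoxy-5-(methoxymethoxy)benzaldehyde | COCOc1cc(C=O)cc(OC)c1OC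
F6 | step 1 | 3,4-dimethoxy-5-(methoxymethoxy)phenyl formate | COCOc1cc(OC=O)cc(OC)c1OC
F7 | step 1 | 3,4-dimethoxy-5-(methoxymethoxy)phenol | COCOc1cc(O)cc(OC)c1OC
F8 | step 1 | 3,4-dimethoxy-5-(methoxymethoxy)phenyl N-(propan-2-yl)carbamate | COCOc1cc(OC(=O)NC(C)C)cc(OC)c1OC
F9 | step 1 | 3,4-dimethoxy-5-(methoxymethoxy)phenyl N-[tert-butyl(dimethyl)silyl]-N-(propan-2-yl)carbamate | COCOc1cc(OC(=O)N(C(C)C)[Si](C)(C)C(C)(C)C)cc(OC)c1OC
F10 | step 1 | 4,5-dimethoxy-3-(methoxymethoxy)-2-(trimethylsilyl)phenyl N-[tert-butyl(dimethyl)silyl]-N-(propan-2-yl)carbamate | COCOc1c([Si](C)(C)C)c(OC(=O)N(C(C)C)[Si](C)(C)C(C)(C)C)cc(OC)c1OC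
F11 | step 1 | 4,5-dimethoxy-3-(methoxymethoxy)-2-(trimethylsilyl)phenyl N-(propan-2-yl)carbamate | COCOc1c([Si](C)(C)C)c(OC(=O)NC(C)C)cc(OC)c1OC
F12 | step 1 | 4,5-dimethoxy-3-(methoxymethoxy)-2-(trimethylsilyl)phenol | COCOc1c([Si](C)(C)C)c(O)cc(OC)c1OC
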